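The runs are simulated on assumed constants.

The pitfall in the noon run is to take a flattening curve for a slow reaction and let the product climb on towards the 20 min of the winter run.

| flask | starting material | coupling partner | time |
|---|---|---|---|
| noon | 0.120 M | 0.132 M |  |
| dawn | 0.360 M | 0.132 M |  |
| dusk | 0.120 M | 0.260 M |  |
| winter | 0.120 M | 0.132 M | 20 min |

- noon run (time / min: [product] / M): 0.20: 0.0035; 0.32: 0.0048; 0.51: 0.0077; 0.81: 0.0113; 1.3: 0.0164; 2.0: 0.0184; 3.2: 0.0221; 5.1: 0.0238
- dawn run (time / min: [product] / M): 0.20: 0.0110; 0.32: 0.0159; 0.51: 0.0219; 0.81: 0.0314; 1.3: 0.0414; 2.0: 0.0497; 3.2: 0.0575; 5.1: 0.0620
- dusk run (time / min: [product] / M): 0.20: 0.0072; 0.32: 0.0107; 0.51: 0.0151; 0.81: 0.0217; 1.3: 0.0281; 2.0: 0.0338; 3.2: 0.0384; 5.1: 0.0407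

(each reading ± 4 × 10⁻⁴ M)

* reaction order in [coupling partner] at the outset, round the charge of the noon run, defined at two percent of the starting material turned into product
* reaction order in [starting material] at the outset, round the charge of the noon run, defined at two percent of the starting material turned into product (one fixed amount of product, the same in the runs compared)
* product in the winter run at 20 min, as a share of the starting material charged

- Overall: starting material + coupling partner -> product.
- Constant volume, constant temperature.
- An order is taken over about fifteen percent of the charge, up and down.

1. The opening slope of the noon run, first reading over its time, is 0.0175 M min⁻¹. The stall lifetime, the last reading over that slope, is the time the opening rate would take to make the product seen at the end: 1.36 min. If the rise is a single exponential, each lifetime shrinks the gap to the plateau by a factor of e.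

2. Objection: the first reading carries a scatter of 11.4 %. The dawn run has a larger first reading and, from a different charge, gives 1.13 min, shorter than the noon value. The noon value therefore stands as the cautious one, since a shorter lifetime would count more lifetimes.

3. Objection: the last noon reading may still be short of the plateau. With the noon lifetime, its reckoned gap at 5.1 min is 2.35 %, so the noon plateau reads about 0.02437 M.

4. Objection: a slow second rise could hide behind the flat end. Between the last two noon readings, the lifetime predicts a rise of 0.00174 M, and the readings show 0.00170 M.

5. The winter run repeats the noon charge, and 20 min is 14.7 lifetimes, which leaves a reckoned gap of 4.11 × 10⁻⁷ of the plateau. The reckoning here commits to 20.3 % of the starting material charged, the limiting reagent of this charge.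

The forecast gives orders of 1 in coupling partner and 1 in starting material, and 20.5 %, above the reckoning here. Its ground is that “both predict that noon's repeat stays on its plateau at 20 min”.

The flask gives orders of 1.1 and 1.1, and 20.7 %.

    starting material + coupling partner → product (1.212 M⁻¹ min⁻¹)
    starting material → decomposed substrate (0.5520 min⁻¹)

The winter flask stalls because starting material goes to decomposed substrate: without that loss, the product at 20 min is 78.8 %, against 20.7 % as it is. The 14.7 lifetimes of the count put the winter flask on its plateau. In the dusk run, the same reckoning gives a lifetime of 1.13 min and a plateau of 0.0412 M. Product equal to a quarter of the starting material charged is then reckoned for 1.48 min, and the dusk flask reaches it at 1.49 min.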